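**Assumption and notation (one line):** the target is made exactly as drawn, i.e. with a 2,3-cis (2S,3S) dihydrobenzofuran and the (+)-pinoresinol-type furofuran; Fs = (1S,3aR,4S,6aR)-4-(4-hydroxy-3,5-dimethoxyphenyl)tetrahydro-1H,3H-furo[3,4-c]furan-1-yl; C7/C8 (and C7'/C8'/C9) are lignan locants, C7/C8 of the new C6–C3 unit become C2/C3 of the dihydrobenzofuran.

## Retrosynthetic overview

1. Target ⇐ ester methanolysis and one-carbon trimming (periodate, NaBH4) of a 2,3-cis dihydrobenzofuran that carries a glyceraldehyde-derived dioxolane at C3; this ring ⇐ Mitsunobu SN2 closure (inversion at C2) of the syn-hydroboration product of a trisubstituted alkene.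
2. Alkene ⇐ key disconnection at the aryl C5–C8 bond: photochemical aryl-radical hydroarylation of an aryl alkyne with 5-iodomedioresinol, the phenolic O–H fixing the alkene geometry.
3. Aryl alkyne ⇐ Sonogashira coupling of 4-iodo-2-methoxyphenyl pivalate with (R)-4-ethynyl-2,2-dimethyl-1,3-dioxolane (from (S)-glyceraldehyde acetonide).
4. 5-Iodomedioresinol ⇐ 5,5'-diiodopinoresinol ⇐ pinoresinol diacetate ⇐ lariciresinol diacetate (photochemical 1,5-HAT C–H etherification) ⇐ (−)-hydroxymatairesinol (LiAlH4, acid).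
5. Ring order: lactone → tetrahydrofuran → furofuran (second tetrahydrofuran) → dihydrobenzofuran last.

## Route

Step 1
Reactants: 1 (−)-7-hydroxymatairesinol (HMR)
Product: 3 (+)-lariciresinol, via 7-hydroxysecoisolariciresinol 2 (not isolated)
Conditions: LiAlH4, THF, 0 °C → rt; then 1 M HCl to pH 2, rt
Reagents that add atoms: none
Why: Hydride reduction of the lactone gives the 7,9,9'-triol, and on acidification the p-hydroxybenzylic C7–OH ionises (quinone methide/benzyl cation) and is captured 5-exo by O9' to give the thermodynamic 7,8-trans tetrahydrofuran, so C7 is set by the purchased C8/C8' centres (known reduction–cycloetherification of HMR).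

Step 2
Reactants: 3 (+)-lariciresinol
Product: 4 (+)-lariciresinol 4,4'-di-O-acetate
Conditions: Ac2O (2.2 equiv), 1 M NaOH aq., THF, 0 °C
Reagents that add atoms: acetic anhydride, CC(=O)OC(C)=O
Why: Schotten–Baumann acylation acetylates only the phenoxides, which leaves the primary C9–OH free and masks the phenols against the oxidant of step 3.

Step 3
Reactants: 4 (+)-lariciresinol 4,4'-di-O-acetate
Product: 5 (+)-pinoresinol di-O-acetate
Conditions: PhI(OAc)2, I2, NaHCO3, cyclohexane/CH2Cl2, visible light (W lamp), 25 °C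
Reagents that add atoms: none
Why: Hypoiodite (Suárez) reaction: light cleaves the O–I bond formed in situ, the C9 alkoxy radical abstracts the cis-disposed benzylic C7'–H by 1,5-HAT (C7–H is only 1,4), and the benzylic iodide/cation is closed by O9 on the convex face, so the aryl group ends exo (7'S) under control of C8/C8'.

Step 4
Reactants: 5 (+)-pinoresinol di-O-acetate
Product: 7 5,5'-diiodopinoresinol, via (+)-pinoresinol 6 (not isolated)
Conditions: K2CO3, MeOH, rt; then I2 (2.1 equiv), 0 °C → rt
Reagents that add atoms: iodine, II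
Why: Methanolysis frees both phenols and the phenoxides undergo electrophilic iodination at their only free ortho position (C5 and C5'), as in the iodination of vanillin.

Step 5
Reactants: 7 5,5'-diiodopinoresinol
Product: 8 5-iodomedioresinol
Conditions: NaOMe, CuI (20 mol %), MeOH/DMF, 100 °C, stopped at ca. 50 % conversion; 7 recycled
Reagents that add atoms: sodium methoxide, [Na+].[O-]C
Why: Copper-catalysed Ullmann-type methoxylation of an o-iodophenol (the 5-iodovanillin → syringaldehyde reaction); the two sites of the C2-symmetric diiodide are equivalent, so this is a statistical desymmetrisation and 8 is separated from recovered 7 and the bis-methoxy product.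

Step 6
Reactants: 9 4-iodo-2-methoxyphenol
Product: 10 4-iodo-2-methoxyphenyl pivalate
Conditions: PivCl, Et3N, DMAP (cat.), CH2Cl2, 0 °C → rt
Reagents that add atoms: pivaloyl chloride, CC(C)(C)C(Cl)=O
Why: O-acylation; the pivalate masks the phenol and makes the ring electron-poor enough for a clean SN2 at its benzylic carbon in step 11.

Step 7
Reactants: 11 (S)-glyceraldehyde acetonide
Product: 12 (R)-4-ethynyl-2,2-dimethyl-1,3-dioxolane
Conditions: Ohira–Bestmann reagent, K2CO3, MeOH, 0 °C → rt
Reagents that add atoms: dimethyl (1-diazo-2-oxopropyl)phosphonate, CC(=O)C(=[N+]=[N-])P(=O)(OC)OC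
Why: Seyferth–Gilbert homologation under mild K2CO3/MeOH conditions turns the aldehyde into the terminal alkyne without epimerising the purchased stereocentre (S → R is only a CIP priority change).

Step 8
Reactants: 10 4-iodo-2-methoxyphenyl pivalate; 12 (R)-4-ethynyl-2,2-dimethyl-1,3-dioxolane
Product: 13 4-{[(4R)-2,2-dimethyl-1,3-dioxolan-4-yl]ethynyl}-2-methoxyphenyl pivalate
Conditions: Pd(PPh3)2Cl2 (2 mol %), CuI (4 mol %), Et3N, THF, rt
Reagents that add atoms: none
Why: Sonogashira coupling of an aryl iodide with a terminal alkyne; the propargylic stereocentre is not involved.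

Step 9
Reactants: 8 5-iodomedioresinol; 13 aryl alkyne
Product: 14 (Z)-alkene with the two aryl groups trans (aryl and dioxolane cis)
Conditions: 13 (3 equiv), Ru(bpy)3(PF6)2 (2 mol %), Et3N (3 equiv), MeCN, 450 nm LEDs, 25 °C, degassed
Reagents that add atoms: none
Why: Proposed new method: the α-aminoalkyl radical formed from Et3N by reductive quenching of Ru(II)* abstracts iodine from 8 (XAT), the aryl radical adds to the alkyne carbon remote from the aryl group of 13 to give the linear α-aryl vinyl radical, and this is quenched intramolecularly by 1,5-H transfer from the neighbouring phenolic O–H, so H enters cis to the new aryl group and the C5–C8 bond is formed with defined geometry, after which Ru(I) reduces the phenoxyl radical and closes the cycle; the closest known reactions are XAT-triggered aryl-radical couplings of aryl iodides and photoredox Meerwein-type hydroarylations of alkynes, which have no O–H relay and give E/Z mixtures, and the low triplet energy of Ru(bpy)3 is chosen to avoid sensitised E/Z scrambling.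

Step 10
Reactants: 14 (Z)-alkene
Product: 16 (1R,2R)-alcohol, via organoborane 15 (not isolated)
Conditions: BH3·SMe2 (5 equiv), THF, 0 → 40 °C; then 30 % H2O2, aq. NaHCO3, 0 °C → rt; diastereomers separated
Reagents that add atoms: borane–dimethyl sulfide (boron of 15 only), [BH3-][S+](C)C; hydrogen peroxide (oxygen of 16), OO
Why: Hydroboration–oxidation adds H (C8) and OH (C7) syn with boron at the less substituted benzylic carbon; with the dioxolane C–H eclipsing the alkene (A1,3 strain from the cis aryl group) borane is expected to enter anti to the allylic C–C bond and syn to C–O (Houk model), which gives the (1R,2R) isomer, and oxidation retains configuration.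

Step 11
Reactants: 16 (1R,2R)-alcohol
Product: 17 (2S,3R)-2,3-cis-dihydrobenzofuran acetonide
Conditions: PPh3, DIAD, THF, 0 °C → rt
Reagents that add atoms: none
Why: Mitsunobu cycloetherification: the ortho phenol displaces the oxyphosphonium group at C7 in a 5-exo-tet SN2 with inversion (the p-pivaloyloxy group disfavours ionisation), which converts the syn adduct into the 2,3-cis ring with C2 = S.

Step 12
Reactants: 17 cis-dihydrobenzofuran acetonide
Product: 18 syringyl O-acetate of 17
Conditions: Ac2O, pyridine, DMAP (cat.), CH2Cl2, rt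
Reagents that add atoms: acetic anhydride, CC(=O)OC(C)=O
Why: Acylation of the only remaining free hydroxyl protects the periodate-sensitive 2,6-dimethoxyphenol before the glycol cleavage.

Step 13
Reactants: 18 syringyl O-acetate
Product: 21 target CNP0126146.1, via cis-aldehyde 19 (not isolated), via diester alcohol 20 (not isolated)
Conditions: H5IO6 (1.5 equiv), EtOAc, 0 °C; filter, concentrate; NaBH4, MeOH, −10 °C; then K2CO3, MeOH, 25 °C
Reagents that add atoms: none
Why: Periodic acid hydrolyses the terminal acetonide and cleaves the glycol, the enolisable cis-aldehyde is reduced at once by NaBH4 before it can epimerise at C3, and K2CO3/MeOH methanolyses both aryl esters; no stereocentre is touched (C3 becomes S only by CIP priority change).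

## Compound list

1 | (−)-7-hydroxymatairesinol (HMR), (3R,4R)-4-[(S)-hydroxy(4-hydroxy-3-methoxyphenyl)methyl]-3-(4-hydroxy-3-methoxybenzyl)oxolan-2-one | COc1cc(C[C@H]2C(=O)OC[C@@H]2[C@H](O)c2ccc(O)c(OC)c2)ccc1O | starting material
2 | 7-hydroxysecoisolariciresinol, (1S,2R,3R)-1-(4-hydroxy-3-methoxyphenyl)-2-(hydroxymethyl)-3-(4-hydroxy-3-methoxybenzyl)butane-1,4-diol | COc1cc(C[C@@H](CO)[C@H](CO)[C@H](O)c2ccc(O)c(OC)c2)ccc1O | intermediate
3 | (+)-lariciresinol, 4-{[(3R,4R,5S)-5-(4-hydroxy-3-methoxyphenyl)-4-(hydroxymethyl)oxolan-3-yl]methyl}-2-methoxyphenol | COc1cc([C@H]2OC[C@H](Cc3ccc(O)c(OC)c3)[C@@H]2CO)ccc1O | intermediate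
4 | (+)-lariciresinol 4,4'-di-O-acetate (both phenols acetylated, primary OH free) | COc1cc([C@H]2OC[C@H](Cc3ccc(OC(C)=O)c(OC)c3)[C@@H]2CO)ccc1OC(C)=O | intermediate
5 | (+)-pinoresinol di-O-acetate, (1S,3aR,4S,6aR)-1,4-bis(4-acetoxy-3-methoxyphenyl)tetrahydro-1H,3H-furo[3,4-c]furan (both aryl groups exo) | COc1cc([C@H]2OC[C@H]3[C@@H]2CO[C@@H]3c2ccc(OC(C)=O)c(OC)c2)ccc1OC(C)=O | intermediate
6 | (+)-pinoresinol, 4,4'-[(1S,3aR,4S,6aR)-tetrahydro-1H,3H-furo[3,4-c]furan-1,4-diyl]bis(2-methoxyphenol) | COc1cc([C@H]2OC[C@H]3[C@@H]2CO[C@@H]3c2ccc(O)c(OC)c2)ccc1O | intermediate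
7 | 5,5'-diiodo-(+)-pinoresinol, 4,4'-[(1S,3aR,4S,6aR)-tetrahydro-1H,3H-furo[3,4-c]furan-1,4-diyl]bis(2-iodo-6-methoxyphenol) | COc1cc([C@H]2OC[C@H]3[C@@H]2CO[C@@H]3c2cc(I)c(O)c(OC)c2)cc(I)c1O | intermediate
8 | 5-iodo-(+)-medioresinol, 4-(Fs)-2-iodo-6-methoxyphenol | COc1cc([C@H]2OC[C@H]3[C@@H]2CO[C@@H]3c2cc(OC)c(O)c(OC)c2)cc(I)c1O | intermediate
9 | 4-iodo-2-methoxyphenol | COc1cc(I)ccc1O | starting material
10 | 4-iodo-2-methoxyphenyl pivalate | COc1cc(I)ccc1OC(=O)C(C)(C)C | intermediate
11 | (S)-2,2-dimethyl-1,3-dioxolane-4-carbaldehyde ((S)-glyceraldehyde acetonide) | O=C[C@@H]1COC(C)(C)O1 | starting material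
12 | (R)-4-ethynyl-2,2-dimethyl-1,3-dioxolane | C#C[C@@H]1COC(C)(C)O1 | intermediate
13 | 4-{[(4R)-2,2-dimethyl-1,3-dioxolan-4-yl]ethynyl}-2-methoxyphenyl pivalate | COc1cc(C#C[C@@H]2COC(C)(C)O2)ccc1OC(=O)C(C)(C)C | intermediate
14 | 4-{(Z)-2-[(4R)-2,2-dimethyl-1,3-dioxolan-4-yl]-2-[5-(Fs)-2-hydroxy-3-methoxyphenyl]ethenyl}-2-methoxyphenyl pivalate (aryl groups trans across C=C) | COc1cc(/C=C(/c2cc([C@H]3OC[C@H]4[C@@H]3CO[C@@H]4c3cc(OC)c(O)c(OC)c3)cc(OC)c2O)[C@@H]2COC(C)(C)O2)ccc1OC(=O)C(C)(C)C | intermediate
15 | organoborane from syn addition of H–BH2 to 14, boron on the carbon bearing the pivaloyloxyaryl group, same configuration as 16 with BH2 in place of OH (drawn as R–BH2; the phenolic OH groups are O-borylated in the flask) | COc1cc([C@H](B)[C@@H](c2cc([C@H]3OC[C@H]4[C@@H]3CO[C@@H]4c3cc(OC)c(O)c(OC)c3)cc(OC)c2O)[C@@H]2COC(C)(C)O2)ccc1OC(=O)C(C)(C)C | intermediate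
16 | 4-{(1R,2R)-2-[(4R)-2,2-dimethyl-1,3-dioxolan-4-yl]-2-[5-(Fs)-2-hydroxy-3-methoxyphenyl]-1-hydroxyethyl}-2-methoxyphenyl pivalate | COc1cc([C@H](O)[C@@H](c2cc([C@H]3OC[C@H]4[C@@H]3CO[C@@H]4c3cc(OC)c(O)c(OC)c3)cc(OC)c2O)[C@@H]2COC(C)(C)O2)ccc1OC(=O)C(C)(C)C | intermediate
17 | 4-[(2S,3R)-3-[(4R)-2,2-dimethyl-1,3-dioxolan-4-yl]-5-(Fs)-7-methoxy-2,3-dihydro-1-benzofuran-2-yl]-2-methoxyphenyl pivalate (2,3-cis) | COc1cc([C@H]2Oc3c(OC)cc([C@H]4OC[C@H]5[C@@H]4CO[C@@H]5c4cc(OC)c(O)c(OC)c4)cc3[C@H]2[C@@H]2COC(C)(C)O2)ccc1OC(=O)C(C)(C)C | intermediate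
18 | 17 with the 4-hydroxy-3,5-dimethoxyphenyl OH acetylated (2,3-cis) | COc1cc([C@H]2Oc3c(OC)cc([C@H]4OC[C@H]5[C@@H]4CO[C@@H]5c4cc(OC)c(OC(C)=O)c(OC)c4)cc3[C@H]2[C@@H]2COC(C)(C)O2)ccc1OC(=O)C(C)(C)C | intermediate
19 | (2S,3R)-3-formyl analogue of 18 (2,3-cis aldehyde, dioxolane replaced by CHO) | COc1cc([C@H]2Oc3c(OC)cc([C@H]4OC[C@H]5[C@@H]4CO[C@@H]5c4cc(OC)c(OC(C)=O)c(OC)c4)cc3[C@H]2C=O)ccc1OC(=O)C(C)(C)C | intermediate
20 | (2S,3S)-3-(hydroxymethyl) compound still carrying the aryl pivalate and the syringyl acetate (2,3-cis) | COc1cc([C@H]2Oc3c(OC)cc([C@H]4OC[C@H]5[C@@H]4CO[C@@H]5c4cc(OC)c(OC(C)=O)c(OC)c4)cc3[C@H]2CO)ccc1OC(=O)C(C)(C)C | intermediate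
21 | CNP0126146.1, 4-[(2S,3S)-5-(Fs)-3-(hydroxymethyl)-7-methoxy-2,3-dihydro-1-benzofuran-2-yl]-2-methoxyphenol (2,3-cis) | COc1cc([C@H]2Oc3c(OC)cc([C@H]4OC[C@H]5[C@@H]4CO[C@@H]5c4cc(OC)c(O)c(OC)c4)cc3[C@H]2CO)ccc1O | target

## Step count and risks

Total steps: 13. Longest linear sequence: 10 steps (1 → 21 through steps 1–5 and 9–13).

The step most likely to fail is the new photochemical hydroarylation (step 9). Hydrodeiodination of 8 by the amine, intermolecular quenching of the vinyl radical and sensitised E/Z scrambling could all erode it. Its fallback uses known chemistry and sets out from 13. Copper-catalysed syn-borylation (CuCl, Xantphos, NaOtBu, B2pin2, MeOH, THF, rt) places boron β to the aryl ring and gives the (Z)-alkenyl pinacol boronate F1. Suzuki–Miyaura coupling of F1 with 8 (Pd(dppf)Cl2, K3PO4, dioxane/H2O, 60 °C) proceeds with retention of geometry and comes back to the route at 14.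

The second risk is the hydroboration of step 10. The trisubstituted stilbene is hindered, the free phenols consume borane, and the facial preference imposed by the dioxolane is a model-based prediction that may be modest or even opposite in sense. The fallback sets out from 14 and changes how the two new centres are made. Iodine-mediated oxidative cyclisation of the o-hydroxystilbene (I2, K2CO3, THF, rt) gives the 2-aryl-3-dioxolanyl benzofuran F2. Heterogeneous hydrogenation (H2, Rh/Al2O3, EtOAc, stopped after one equivalent to spare the benzylic ethers) adds both hydrogens to one face and gives the 2,3-cis dihydrobenzofuran directly. This comes back to the route at 17 and bypasses steps 10 and 11; the two cis diastereomers differ at centres next to the dioxolane and are separable.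

The third risk is the hypoiodite C–H etherification of step 3. Acetyl hypoiodite may iodinate the methoxyarenes, and abstraction of the ring C9'–H competes with the benzylic C7'–H. The fallback sets out from 3 and forms the same C7'–O bond from the arene side. DDQ (1.0 equiv, dioxane, 10 °C, partial conversion because the other phenolic ring can also be oxidised) generates the C7' quinone methide, which the C9 hydroxyl captures. This comes back to the route at 6, which is iodinated as in step 4, so step 2, step 3 and the methanolysis are bypassed. It makes no new compound (F0: none).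

## Further compounds

F1 | step 9 | 2-methoxy-4-{(Z)-2-[(4R)-2,2-dimethyl-1,3-dioxolan-4-yl]-2-(4,4,5,5-tetramethyl-1,3,2-dioxaborolan-2-yl)ethenyl}phenyl pivalate | COc1cc(/C=C(/B2OC(C)(C)C(C)(C)O2)[C@@H]2COC(C)(C)O2)ccc1OC(=O)C(C)(C)C
F2 | step 10 | 4-[3-[(4R)-2,2-dimethyl-1,3-dioxolan-4-yl]-5-(Fs)-7-methoxy-1-benzofuran-2-yl]-2-methoxyphenyl pivalate | COc1cc(-c2oc3c(OC)cc([C@H]4OC[C@H]5[C@@H]4CO[C@@H]5c4cc(OC)c(O)c(OC)c4)cc3c2[C@@H]2COC(C)(C)O2)ccc1OC(=O)C(C)(C)C
F0 | step 3 | none | none
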